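**Strategy**

The route rests on cutting ring B at C1–C8a and C3–C4. This exposes a C1–C2–C3 unit with the donor aryl on C1 and a malonate carbon at C3, i.e. a cis-2-aryl-3-(silyloxymethyl)cyclopropane-1,1-diester, and a ring A benzylic chloride that is nucleophilic at C8a and electrophilic at C4. In one flask a Lewis acid lets C8a open the cyclopropane at C1 with inversion, and base then lets C3 alkylate C4, closing ring B and fixing the C1/C2 trans relation. Both phenols are pivalates so that neither benzylic carbon ionizes. C3 is set later by hydrogenation of a C3=C4 alkene directed by the C9' hydroxyl, and C9' is sulfated last.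

Key step: step 11

**Remarks on the chemistry (one line each)**

- Locants: C1 carries the pendant aryl, C2 the C9' arm, C3 the C9 arm, C4 is the ring CH2, C4a/C8a are the fusion carbons; ring A is the fused arene, ring B the saturated ring; these locants are used in all names.
- No error was found in the structures: the target is (1R,2S,3S), all-trans, and the (2S,3S) cis cyclopropane maps onto it by inversion at C1 and retention at C2.
- A 4-alkoxybenzyl alcohol would ionize, and its hydroxyl would open the cyclopropane at oxygen, faster than the aryl-damped cyclopropane is attacked at carbon; ring A is therefore used as the benzylic chloride with O7 as a pivalate, and the alkylation is released by base after the Friedel–Crafts event.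
- The C8 methoxy group, peri to C1, pushes the pendant aryl pseudoaxial, so base equilibration of a C3 ester is not expected to favour the 2,3-trans isomer; C3 is therefore set kinetically.
- The sense of induction in the cyclopropanation is assumed to follow the ligand; the ligand enantiomer that gives the (2S,3S) cyclopropane is used.
- The target is drawn as the free hydrogen sulfate; it is handled as its sodium salt and set free by acidic ion exchange at the end.

**Route**

Step 1
Reactants: 1 2,6-dimethoxyphenol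
Product: 2 4-iodo-2,6-dimethoxyphenol
Conditions: NIS, MeCN, 0 °C to rt
Reagents that add atoms: N-iodosuccinimide, O=C1CCC(=O)N1I
Why: Electrophilic aromatic iodination goes to the position para to the free hydroxyl, both ortho positions being blocked by methoxy groups.

Step 2
Reactants: 2 4-iodo-2,6-dimethoxyphenol
Product: 3 4-iodo-2,6-dimethoxyphenyl pivalate
Conditions: PivCl, Et3N, DMAP (cat.), CH2Cl2, 0 °C to rt
Reagents that add atoms: pivaloyl chloride, CC(C)(C)C(Cl)=O
Why: DMAP-catalysed O-acylation of the hindered phenol installs the ester that later damps the donor power of this aryl.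

Step 3
Reactants: 4 prop-2-yn-1-ol
Product: 5 tert-butyl(diphenyl)(prop-2-yn-1-yloxy)silane
Conditions: TBDPSCl, imidazole, CH2Cl2, rt
Reagents that add atoms: tert-butyl(chloro)diphenylsilane, CC(C)(C)[Si](Cl)(c1ccccc1)c1ccccc1
Why: Imidazole-promoted silylation of a primary alcohol.

Step 4
Reactants: 3 4-iodo-2,6-dimethoxyphenyl pivalate; 5 tert-butyl(diphenyl)(prop-2-yn-1-yloxy)silane
Product: 6 4-{3-[tert-butyl(diphenyl)silyl]oxyprop-1-yn-1-yl}-2,6-dimethoxyphenyl pivalate
Conditions: PdCl2(PPh3)2 (cat.), CuI (cat.), Et3N, THF, rt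
Reagents that add atoms: none
Why: Sonogashira coupling of an aryl iodide with a terminal alkyne tolerates the aryl ester and the silyl ether.

Step 5
Reactants: 6 4-{3-[tert-butyl(diphenyl)silyl]oxyprop-1-yn-1-yl}-2,6-dimethoxyphenyl pivalate
Product: 7 4-{(1Z)-3-[tert-butyl(diphenyl)silyl]oxyprop-1-en-1-yl}-2,6-dimethoxyphenyl pivalate
Conditions: H2 (1 atm), Pd/CaCO3 poisoned with Pb(OAc)2, quinoline, EtOAc, rt
Reagents that add atoms: none
Why: Syn semihydrogenation of the alkyne on poisoned palladium gives the Z alkene that fixes the later cis relation of aryl and CH2OSi.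

Step 6
Reactants: 8 dimethyl malonate
Product: 9 dimethyl 2-(phenyl-λ3-iodanylidene)propanedioate (the phenyliodonium ylide of dimethyl malonate)
Conditions: PhI(OAc)2, KOH, MeCN, 0 °C
Reagents that add atoms: (diacetoxyiodo)benzene, CC(=O)OI(OC(C)=O)c1ccccc1
Why: Base-mediated condensation of the malonate with the iodane gives the isolable iodonium ylide, a carbene source that avoids diazo compounds.

Step 7
Reactants: 7 4-{(1Z)-3-[tert-butyl(diphenyl)silyl]oxyprop-1-en-1-yl}-2,6-dimethoxyphenyl pivalate; 9 dimethyl 2-(phenyl-λ3-iodanylidene)propanedioate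
Product: 10 dimethyl (2S,3S)-2-{[tert-butyl(diphenyl)silyl]oxymethyl}-3-[3,5-dimethoxy-4-(pivaloyloxy)phenyl]cyclopropane-1,1-dicarboxylate (aryl cis to CH2OSi)
Conditions: [Cu(MeCN)4]PF6 (cat.), chiral side-arm bis(oxazoline) ligand (cat.), 4 Å MS, toluene, 0 °C to rt
Reagents that add atoms: none
Why: Copper-carbene transfer from a malonate iodonium ylide to a cis-1,2-disubstituted alkene is a concerted, stereospecific cyclopropanation, so the Z geometry becomes the cis ring relation and the chiral bis(oxazoline) ligand selects the alkene face that gives the (2S,3S) enantiomer.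

Step 8
Reactants: 11 syringaldehyde (4-hydroxy-3,5-dimethoxybenzaldehyde)
Product: 12 4-formyl-2,6-dimethoxyphenyl pivalate
Conditions: PivCl, Et3N, DMAP (cat.), CH2Cl2, 0 °C to rt
Reagents that add atoms: pivaloyl chloride, CC(C)(C)C(Cl)=O
Why: O-acylation of the phenol places the acyl group that will keep the future C4 position from ionizing.

Step 9
Reactants: 12 4-formyl-2,6-dimethoxyphenyl pivalate
Product: 13 4-(hydroxymethyl)-2,6-dimethoxyphenyl pivalate
Conditions: NaBH4, THF/MeOH, 0 °C
Reagents that add atoms: none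
Why: Borohydride reduction of the aldehyde is much faster than attack on the hindered aryl pivalate.

Step 10
Reactants: 13 4-(hydroxymethyl)-2,6-dimethoxyphenyl pivalate
Product: 14 4-(chloromethyl)-2,6-dimethoxyphenyl pivalate
Conditions: SOCl2, pyridine (cat.), CH2Cl2, 0 °C to rt
Reagents that add atoms: thionyl chloride, ClS(Cl)=O
Why: Chlorodehydroxylation of the benzylic alcohol through its chlorosulfite gives a chloride that the para acyloxy group keeps from ionizing.

Step 11
Reactants: 10 dimethyl (2S,3S)-2-{[tert-butyl(diphenyl)silyl]oxymethyl}-3-[3,5-dimethoxy-4-(pivaloyloxy)phenyl]cyclopropane-1,1-dicarboxylate; 14 4-(chloromethyl)-2,6-dimethoxyphenyl pivalate (excess)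
Product: 16 dimethyl (1R,2S)-2-{[tert-butyl(diphenyl)silyl]oxymethyl}-1-[3,5-dimethoxy-4-(pivaloyloxy)phenyl]-6,8-dimethoxy-7-(pivaloyloxy)-1,4-dihydronaphthalene-3,3(2H)-dicarboxylate (1,2-trans), via open-chain Friedel–Crafts adduct 15 (not isolated)
Conditions: Sc(OTf)3 (cat.), ClCH2CH2Cl/(CF3)2CHOH, 40 °C; volatiles removed; then Cs2CO3, NaI (cat.), MeCN (dilute), 40 °C, same flask
Reagents that add atoms: none
Why: Proposed new method: Sc(OTf)3 chelates the geminal diester of 10 and polarizes the C1–C3 bond, the ring carbon of 14 that is ortho to OMe, para to OMe and ortho to CH2Cl (the future C8a) attacks C1 anti to the departing malonate carbon in an SN2-like Friedel–Crafts step to give 15, and carbonate then converts the released malonate C–H into the carbanion that displaces the benzylic chloride at C4. The closest known reactions are the Lewis-acid-catalysed, invertive Friedel–Crafts opening of 2-arylcyclopropane-1,1-diesters by electron-rich arenes, their (3+3) cyclodimerization to 1-aryltetralins and the intramolecular benzylation of malonates; joining the two events into a two-component (3+3) annulation with an ortho-unsubstituted benzylic chloride is the new part. Ring B closes in the second event by a 6-exo-tet alkylation of C3 onto C4. C1 is set by inversion at the cyclopropane carbon and C2 is carried through untouched, so the cis cyclopropane gives the 1,2-trans tetralin. The step needs C-alkylation without ionization at C1 or C4 and a single regioisomer: the two para pivalates damp both benzylic positions so that 10 neither epimerizes nor racemizes and 14 does not ionize under the Lewis acid, 14 carries no nucleophilic heteroatom and is used in excess to outrun cyclodimerization of 10, and its two reactive ring carbons are equivalent by symmetry.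

Step 12
Reactants: 16 dimethyl (1R,2S)-2-{[tert-butyl(diphenyl)silyl]oxymethyl}-1-[3,5-dimethoxy-4-(pivaloyloxy)phenyl]-6,8-dimethoxy-7-(pivaloyloxy)-1,4-dihydronaphthalene-3,3(2H)-dicarboxylate
Product: 17 methyl (1R,2S,3RS)-2-{[tert-butyl(diphenyl)silyl]oxymethyl}-1-[3,5-dimethoxy-4-(pivaloyloxy)phenyl]-6,8-dimethoxy-7-(pivaloyloxy)-1,2,3,4-tetrahydronaphthalene-3-carboxylate (both C3 epimers)
Conditions: LiCl, H2O, DMSO, 140 °C
Reagents that add atoms: none
Why: Krapcho dealkoxycarbonylation (chloride SN2 demethylation, loss of CO2, protonation) removes one ester under near-neutral conditions that the hindered aryl pivalates and the silyl ether should survive, and the C3 configuration formed here is erased in the next step.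

Step 13
Reactants: 17 methyl (1R,2S,3RS)-2-{[tert-butyl(diphenyl)silyl]oxymethyl}-1-[3,5-dimethoxy-4-(pivaloyloxy)phenyl]-6,8-dimethoxy-7-(pivaloyloxy)-1,2,3,4-tetrahydronaphthalene-3-carboxylate
Product: 19 methyl (1R,2S)-2-{[tert-butyl(diphenyl)silyl]oxymethyl}-1-[3,5-dimethoxy-4-(pivaloyloxy)phenyl]-6,8-dimethoxy-7-(pivaloyloxy)-1,2-dihydronaphthalene-3-carboxylate (C3=C4), via α-phenylselanyl ester 18 (not isolated)
Conditions: LDA, THF, −78 °C; PhSeBr; then H2O2, pyridine, CH2Cl2, 0 °C to rt
Reagents that add atoms: none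
Why: α-Selenenylation of the ester enolate followed by selenoxide syn-elimination should run toward the benzylic C4–H and give the conjugated C3=C4 ester.

Step 14
Reactants: 19 methyl (1R,2S)-2-{[tert-butyl(diphenyl)silyl]oxymethyl}-1-[3,5-dimethoxy-4-(pivaloyloxy)phenyl]-6,8-dimethoxy-7-(pivaloyloxy)-1,2-dihydronaphthalene-3-carboxylate
Product: 20 4-[(1R,2S)-2-{[tert-butyl(diphenyl)silyl]oxymethyl}-7-hydroxy-3-(hydroxymethyl)-6,8-dimethoxy-1,2-dihydronaphthalen-1-yl]-2,6-dimethoxyphenol
Conditions: i-Bu2AlH (excess), CH2Cl2, −78 to 0 °C; aq. potassium sodium tartrate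
Reagents that add atoms: none
Why: The aluminium hydride reduces the conjugated ester in 1,2 fashion to the allylic alcohol and cleaves both aryl pivalates reductively, while the silyl ether stays.

Step 15
Reactants: 20 4-[(1R,2S)-2-{[tert-butyl(diphenyl)silyl]oxymethyl}-7-hydroxy-3-(hydroxymethyl)-6,8-dimethoxy-1,2-dihydronaphthalen-1-yl]-2,6-dimethoxyphenol
Product: 21 {[(1R,2S)-7-(benzyloxy)-1-[4-(benzyloxy)-3,5-dimethoxyphenyl]-3-[(benzyloxy)methyl]-6,8-dimethoxy-1,2-dihydronaphthalen-2-yl]methoxy}(tert-butyl)diphenylsilane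
Conditions: NaH, BnBr, n-Bu4NI (cat.), THF/DMF, 0 °C to rt
Reagents that add atoms: benzyl bromide, BrCc1ccccc1
Why: Williamson etherification of the two phenoxides and the primary alkoxide caps C9–OH and both phenols, TBDPS being the silyl group least prone to O-to-O migration under these conditions.

Step 16
Reactants: 21 {[(1R,2S)-7-(benzyloxy)-1-[4-(benzyloxy)-3,5-dimethoxyphenyl]-3-[(benzyloxy)methyl]-6,8-dimethoxy-1,2-dihydronaphthalen-2-yl]methoxy}(tert-butyl)diphenylsilane
Product: 22 [(1R,2S)-7-(benzyloxy)-1-[4-(benzyloxy)-3,5-dimethoxyphenyl]-3-[(benzyloxy)methyl]-6,8-dimethoxy-1,2-dihydronaphthalen-2-yl]methanol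
Conditions: n-Bu4NF, THF, rt
Reagents that add atoms: none
Why: Fluoride cleaves the Si–O bond and leaves the benzyl ethers untouched, freeing the C9' hydroxyl alone.

Step 17
Reactants: 22 [(1R,2S)-7-(benzyloxy)-1-[4-(benzyloxy)-3,5-dimethoxyphenyl]-3-[(benzyloxy)methyl]-6,8-dimethoxy-1,2-dihydronaphthalen-2-yl]methanol
Product: 23 [(1R,2S,3S)-7-(benzyloxy)-1-[4-(benzyloxy)-3,5-dimethoxyphenyl]-3-[(benzyloxy)methyl]-6,8-dimethoxy-1,2,3,4-tetrahydronaphthalen-2-yl]methanol (all-trans)
Conditions: [Ir(cod)(PCy3)(py)]PF6 (cat.), H2 (1 atm), CH2Cl2, rt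
Reagents that add atoms: none
Why: In this hydroxyl-directed hydrogenation the cationic iridium complex binds the C9' hydroxyl and adds H2 to the C3=C4 face syn to it, so C3–H ends cis to the C9' arm and the C9 arm trans to it (2,3-trans), the pseudoaxial C1 aryl shielding the other face.

Step 18
Reactants: 23 [(1R,2S,3S)-7-(benzyloxy)-1-[4-(benzyloxy)-3,5-dimethoxyphenyl]-3-[(benzyloxy)methyl]-6,8-dimethoxy-1,2,3,4-tetrahydronaphthalen-2-yl]methanol
Product: 24 [(1R,2S,3S)-7-(benzyloxy)-1-[4-(benzyloxy)-3,5-dimethoxyphenyl]-3-[(benzyloxy)methyl]-6,8-dimethoxy-1,2,3,4-tetrahydronaphthalen-2-yl]methyl hydrogen sulfate (handled as its sodium salt)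
Conditions: SO3·pyridine, pyridine, rt; Na+-form ion-exchange resin
Reagents that add atoms: sulfur trioxide–pyridine complex, [O-]S(=O)(=O)[n+]1ccccc1
Why: O-Sulfation of the only free hydroxyl with the SO3·pyridine complex places the sulfate on C9'.

Step 19
Reactants: 24 [(1R,2S,3S)-7-(benzyloxy)-1-[4-(benzyloxy)-3,5-dimethoxyphenyl]-3-[(benzyloxy)methyl]-6,8-dimethoxy-1,2,3,4-tetrahydronaphthalen-2-yl]methyl hydrogen sulfate
Product: 25 [(1R,2S,3S)-7-hydroxy-1-(4-hydroxy-3,5-dimethoxyphenyl)-3-(hydroxymethyl)-6,8-dimethoxy-1,2,3,4-tetrahydronaphthalen-2-yl]methyl hydrogen sulfate (target)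
Conditions: H2 (1 atm), Pd/C, MeOH, rt; then H+-form sulfonic acid resin
Reagents that add atoms: none
Why: Hydrogenolysis of the three benzyl ethers on palladium does not touch the sulfate monoester, and acidic ion exchange gives the hydrogen sulfate.

**Compound list**

1 | 2,6-dimethoxyphenol | COc1cccc(OC)c1O | starting material
2 | 4-iodo-2,6-dimethoxyphenol | COc1cc(I)cc(OC)c1O | intermediate
3 | 4-iodo-2,6-dimethoxyphenyl pivalate | COc1cc(I)cc(OC)c1OC(=O)C(C)(C)C | intermediate
4 | prop-2-yn-1-ol | OCC#C | starting material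
5 | tert-butyl(diphenyl)(prop-2-yn-1-yloxy)silane | C#CCO[Si](c1ccccc1)(c1ccccc1)C(C)(C)C | intermediate
6 | 4-{3-[tert-butyl(diphenyl)silyl]oxyprop-1-yn-1-yl}-2,6-dimethoxyphenyl pivalate | COc1cc(C#CCO[Si](c2ccccc2)(c2ccccc2)C(C)(C)C)cc(OC)c1OC(=O)C(C)(C)C | intermediate
7 | 4-{(1Z)-3-[tert-butyl(diphenyl)silyl]oxyprop-1-en-1-yl}-2,6-dimethoxyphenyl pivalate | COc1cc(/C=C\CO[Si](c2ccccc2)(c2ccccc2)C(C)(C)C)cc(OC)c1OC(=O)C(C)(C)C | intermediate
8 | dimethyl malonate | COC(=O)CC(=O)OC | starting material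
9 | dimethyl 2-(phenyl-λ3-iodanylidene)propanedioate | COC(=O)[C-](C(=O)OC)[I+]c1ccccc1 | intermediate
10 | dimethyl (2S,3S)-2-{[tert-butyl(diphenyl)silyl]oxymethyl}-3-[3,5-dimethoxy-4-(pivaloyloxy)phenyl]cyclopropane-1,1-dicarboxylate (cis) | COc1cc([C@@H]2[C@H](CO[Si](c3ccccc3)(c3ccccc3)C(C)(C)C)C2(C(=O)OC)C(=O)OC)cc(OC)c1OC(=O)C(C)(C)C | intermediate
11 | syringaldehyde | COc1cc(C=O)cc(OC)c1O | starting material
12 | 4-formyl-2,6-dimethoxyphenyl pivalate | COc1cc(C=O)cc(OC)c1OC(=O)C(C)(C)C | intermediate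
13 | 4-(hydroxymethyl)-2,6-dimethoxyphenyl pivalate | COc1cc(CO)cc(OC)c1OC(=O)C(C)(C)C | intermediate
14 | 4-(chloromethyl)-2,6-dimethoxyphenyl pivalate | COc1cc(CCl)cc(OC)c1OC(=O)C(C)(C)C | intermediate
15 | dimethyl 2-[(1R,2S)-1-[2-(chloromethyl)-4,6-dimethoxy-5-(pivaloyloxy)phenyl]-1-[3,5-dimethoxy-4-(pivaloyloxy)phenyl]-3-{[tert-butyl(diphenyl)silyl]oxy}propan-2-yl]propanedioate | COc1cc([C@H](c2c(CCl)cc(OC)c(OC(=O)C(C)(C)C)c2OC)[C@H](CO[Si](c2ccccc2)(c2ccccc2)C(C)(C)C)C(C(=O)OC)C(=O)OC)cc(OC)c1OC(=O)C(C)(C)C | intermediate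
16 | dimethyl (1R,2S)-2-{[tert-butyl(diphenyl)silyl]oxymethyl}-1-[3,5-dimethoxy-4-(pivaloyloxy)phenyl]-6,8-dimethoxy-7-(pivaloyloxy)-1,4-dihydronaphthalene-3,3(2H)-dicarboxylate | COc1cc([C@@H]2c3c(cc(OC)c(OC(=O)C(C)(C)C)c3OC)CC(C(=O)OC)(C(=O)OC)[C@H]2CO[Si](c2ccccc2)(c2ccccc2)C(C)(C)C)cc(OC)c1OC(=O)C(C)(C)C | intermediate
17 | methyl (1R,2S,3RS)-2-{[tert-butyl(diphenyl)silyl]oxymethyl}-1-[3,5-dimethoxy-4-(pivaloyloxy)phenyl]-6,8-dimethoxy-7-(pivaloyloxy)-1,2,3,4-tetrahydronaphthalene-3-carboxylate | COc1cc([C@@H]2c3c(cc(OC)c(OC(=O)C(C)(C)C)c3OC)CC(C(=O)OC)[C@H]2CO[Si](c2ccccc2)(c2ccccc2)C(C)(C)C)cc(OC)c1OC(=O)C(C)(C)C | intermediate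
18 | 3-(phenylselanyl) derivative of 17 (selenium on C3, C1 and C2 unchanged) | COc1cc([C@@H]2c3c(cc(OC)c(OC(=O)C(C)(C)C)c3OC)CC([Se]c3ccccc3)(C(=O)OC)[C@H]2CO[Si](c2ccccc2)(c2ccccc2)C(C)(C)C)cc(OC)c1OC(=O)C(C)(C)C | intermediate
19 | methyl (1R,2S)-2-{[tert-butyl(diphenyl)silyl]oxymethyl}-1-[3,5-dimethoxy-4-(pivaloyloxy)phenyl]-6,8-dimethoxy-7-(pivaloyloxy)-1,2-dihydronaphthalene-3-carboxylate | COc1cc([C@@H]2c3c(cc(OC)c(OC(=O)C(C)(C)C)c3OC)C=C(C(=O)OC)[C@H]2CO[Si](c2ccccc2)(c2ccccc2)C(C)(C)C)cc(OC)c1OC(=O)C(C)(C)C | intermediate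
20 | 4-[(1R,2S)-2-{[tert-butyl(diphenyl)silyl]oxymethyl}-7-hydroxy-3-(hydroxymethyl)-6,8-dimethoxy-1,2-dihydronaphthalen-1-yl]-2,6-dimethoxyphenol | COc1cc([C@@H]2c3c(cc(OC)c(O)c3OC)C=C(CO)[C@H]2CO[Si](c2ccccc2)(c2ccccc2)C(C)(C)C)cc(OC)c1O | intermediate
21 | {[(1R,2S)-7-(benzyloxy)-1-[4-(benzyloxy)-3,5-dimethoxyphenyl]-3-[(benzyloxy)methyl]-6,8-dimethoxy-1,2-dihydronaphthalen-2-yl]methoxy}(tert-butyl)diphenylsilane | COc1cc([C@@H]2c3c(cc(OC)c(OCc4ccccc4)c3OC)C=C(COCc3ccccc3)[C@H]2CO[Si](c2ccccc2)(c2ccccc2)C(C)(C)C)cc(OC)c1OCc1ccccc1 | intermediate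
22 | [(1R,2S)-7-(benzyloxy)-1-[4-(benzyloxy)-3,5-dimethoxyphenyl]-3-[(benzyloxy)methyl]-6,8-dimethoxy-1,2-dihydronaphthalen-2-yl]methanol | COc1cc([C@@H]2c3c(cc(OC)c(OCc4ccccc4)c3OC)C=C(COCc3ccccc3)[C@H]2CO)cc(OC)c1OCc1ccccc1 | intermediate
23 | [(1R,2S,3S)-7-(benzyloxy)-1-[4-(benzyloxy)-3,5-dimethoxyphenyl]-3-[(benzyloxy)methyl]-6,8-dimethoxy-1,2,3,4-tetrahydronaphthalen-2-yl]methanol | COc1cc([C@@H]2c3c(cc(OC)c(OCc4ccccc4)c3OC)C[C@H](COCc3ccccc3)[C@H]2CO)cc(OC)c1OCc1ccccc1 | intermediate
24 | [(1R,2S,3S)-7-(benzyloxy)-1-[4-(benzyloxy)-3,5-dimethoxyphenyl]-3-[(benzyloxy)methyl]-6,8-dimethoxy-1,2,3,4-tetrahydronaphthalen-2-yl]methyl hydrogen sulfate | COc1cc([C@@H]2c3c(cc(OC)c(OCc4ccccc4)c3OC)C[C@H](COCc3ccccc3)[C@H]2COS(=O)(=O)O)cc(OC)c1OCc1ccccc1 | intermediate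
25 | [(1R,2S,3S)-7-hydroxy-1-(4-hydroxy-3,5-dimethoxyphenyl)-3-(hydroxymethyl)-6,8-dimethoxy-1,2,3,4-tetrahydronaphthalen-2-yl]methyl hydrogen sulfate | COc1cc([C@@H]2c3c(cc(OC)c(O)c3OC)C[C@H](CO)[C@H]2COS(=O)(=O)O)cc(OC)c1O | target

**Step count**

Total: 19 steps. Longest linear sequence: 14 steps (steps 1, 2, 4, 5, 7, 11, 12, 13, 14, 15, 16, 17, 18, 19, from 2,6-dimethoxyphenol).

**Steps most likely to fail, with fallbacks**

1. Step 11. The Friedel–Crafts opening may stall because both partners are electronically damped, the cyclopropane may cyclodimerize instead, or the benzylic chloride may be consumed by the Lewis acid before the base stage. The fallback sets out from 10 and 14, comes back at 16, and reverses the order of the two bonds using known reactions only. Cyclopropane 10 is opened at C1 by methanol under Sc(OTf)3 catalysis (Lewis-acid alcoholysis of 2-arylcyclopropane-1,1-diesters) to give the γ-methoxy malonate F1. Its sodium enolate (NaH, DMF) is benzylated at C3 by 14 (malonate alkylation, forming C3–C4) to give the quaternary malonate F2. TfOH in (CF3)2CHOH/CH2Cl2 then ionizes the C1 methyl ether and ring A closes onto C1 (cationic Friedel–Crafts cyclization of the kind used for 1-aryltetralin lignans). The aryl should settle trans to the C2 arm under substrate control, which gives 16.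

2. Step 7. Enantiofacial discrimination on the hindered Z alkene may be poor, or the ylide may decompose faster than the carbene is transferred. The fallback sets out from 7 and 8, comes back at 10, and introduces the chirality by resolution instead of catalysis. Dimethyl malonate 8 is converted by diazo transfer (4-acetamidobenzenesulfonyl azide, Et3N, MeCN) into dimethyl diazomalonate F3. F3 cyclopropanates 7 stereospecifically under Rh2(esp)2 catalysis to give the racemic cis cyclopropane F4. Preparative chromatography on a chiral stationary phase then delivers the (2S,3S) enantiomer 10.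

3. Step 13. Selenenylation of the hindered tertiary enolate may be incomplete, or the syn-elimination may run toward C2 (possible when selenium enters cis to the C2 hydrogen), which would destroy the C2 stereocentre. The fallback sets out from 17, comes back at 19, and uses an anti elimination, whose geometric demand is the opposite. The lithium enolate of 17 (LDA, THF, −78 °C) is brominated with NBS to give the α-bromo ester F5. DBU in toluene at 80 °C then removes HBr across C3–C4 by E2, the acidic benzylic C4–H being the hydrogen that can stand antiperiplanar to bromine, which gives 19.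

**Further compounds**

F1 | step 11 | dimethyl 2-[(1R,2S)-1-[3,5-dimethoxy-4-(pivaloyloxy)phenyl]-1-methoxy-3-{[tert-butyl(diphenyl)silyl]oxy}propan-2-yl]propanedioate | COc1cc([C@H](OC)[C@H](CO[Si](c2ccccc2)(c2ccccc2)C(C)(C)C)C(C(=O)OC)C(=O)OC)cc(OC)c1OC(=O)C(C)(C)C
F2 | step 11 | dimethyl 2-{[3,5-dimethoxy-4-(pivaloyloxy)phenyl]methyl}-2-[(1R,2S)-1-[3,5-dimethoxy-4-(pivaloyloxy)phenyl]-1-methoxy-3-{[tert-butyl(diphenyl)silyl]oxy}propan-2-yl]propanedioate | COc1cc([C@H](OC)[C@H](CO[Si](c2ccccc2)(c2ccccc2)C(C)(C)C)C(Cc2cc(OC)c(OC(=O)C(C)(C)C)c(OC)c2)(C(=O)OC)C(=O)OC)cc(OC)c1OC(=O)C(C)(C)C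
F3 | step 7 | dimethyl 2-diazopropanedioate | COC(=O)C(=[N+]=[N-])C(=O)OC
F4 | step 7 | racemic cis cyclopropane (1:1 mixture of 10 and its enantiomer) | COc1cc([C@@H]2[C@H](CO[Si](c3ccccc3)(c3ccccc3)C(C)(C)C)C2(C(=O)OC)C(=O)OC)cc(OC)c1OC(=O)C(C)(C)C.COc1cc([C@H]2[C@@H](CO[Si](c3ccccc3)(c3ccccc3)C(C)(C)C)C2(C(=O)OC)C(=O)OC)cc(OC)c1OC(=O)C(C)(C)C
F5 | step 13 | 3-bromo derivative of 17 (bromine on C3, C1 and C2 unchanged) | COc1cc([C@@H]2c3c(cc(OC)c(OC(=O)C(C)(C)C)c3OC)CC(Br)(C(=O)OC)[C@H]2CO[Si](c2ccccc2)(c2ccccc2)C(C)(C)C)cc(OC)c1OC(=O)C(C)(C)C
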